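The earlier runs and the new flask are calculated for substances that don't exist; noise was put on by code.

I began from a one-step world, in which each unit of reagent turned one unit of substrate into product, so the fraction of the racemate converted was simply the reagent's share of it, w.

| flask | left-handed substrate | right-handed substrate | reagent | free catalyst | remark | time |
|---|---|---|---|---|---|---|
| Saturday's | 0.16 M | 0.16 M | 0.048 M (in portions, 2) | 0.27 mM | run made earlier; portions every 8.0 min |  |
| Tuesday's | 0.16 M | 0.16 M | 0.19 M (in portions, 2) | 0.27 mM | run made earlier; portions every 8.0 min |  |
| Thursday's | 0.080 M | 0.080 M | 0.096 M (in portions, 2) | 0.27 mM | run made earlier; portions every 8.0 min |  |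
| flask | 0.16 M | 0.16 M | 0.0960 M (in portions, 2) | 0.27 mM | the portions of reagent follow each other after 8.0 min, the first at the start | 8.0 h |

- Saturday's (time / h: left-handed product / %, right-handed substrate / %): 0.833: 7.6, 43.8; 1.33: 8.7, 44.0; 2.00: 9.0, 43.7; 2.50: 8.2, 43.7; 4.00: 8.6, 44.2; 6.00: 8.0, 43.8; 10.0: 8.8, 43.2
- Tuesday's (time / h: left-handed product / %, right-handed substrate / %): 0.500: 21.3, 32.9; 1.33: 27.2, 29.0; 2.50: 28.8, 26.8; 4.00: 30.7, 25.7; 6.00: 31.2, 26.2; 8.00: 30.5, 24.9; 10.0: 30.9, 25.4
- Thursday's (time / h: left-handed product / %, right-handed substrate / %): 0.833: 23.5, 32.5; 2.50: 30.1, 27.3; 4.00: 29.6, 26.4; 6.00: 30.6, 27.0; 10.0: 31.0, 25.8

(scatter of a reading: 0.5 percentage points)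

- free catalyst is single-handed; left-handed substrate and right-handed substrate are mirror images of each other, charged as a racemate, each of them at the stated concentration
- the reaction counts as stopped when no species that holds the left-handed substrate and right-handed substrate together changes by six tenths of a point or more over the second half of the time

* at 8.0 h, what has stopped the reaction, if anything has (all of the left-handed substrate has reacted / the reagent has run out first / no working catalyst is left / forward and back rates have come level / it is still moving)
* how much left-handed product there is at 8.0 h, in percent of the left-handed substrate and right-handed substrate together charged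
* how much right-handed substrate there is at 8.0 h, in percent of the left-handed substrate and right-handed substrate together charged

For this flask w was 30.0%, with the reagent as limiting reagent. Saturday's run supported the picture: its share was 15.0% and its late readings showed 14.7% converted.

I then asked what each number was worth. In that picture one point of w moved each answer by about half a point, so the charge had to be known well. I set aside the stopping of the catalyst, since w lay below the 55.5% converted at the last reading of Tuesday's run.

The split remained, and I reckoned it as a small correction to an even one. The selectivity factor s, the logarithm of the fraction of left-handed substrate remaining over that of right-handed substrate remaining, read 1.39 from Saturday's run. To first order, the lead over an even split is half of (one minus w), times the negative logarithm of that, times (s minus one) over (s plus one). That gave 2 percentage points. Tuesday's reading of s, 1.43, shifted this by 0.18 points, against a scatter of 0.5 points. My figures were 17.0% left-handed product and 37.0% right-handed substrate.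

The forecast said the reagent has run out first, with 17% and 37.2%, the latter slightly above mine: “Tuesday passed 30% within 0.5 h, so the reagent runs out before the catalyst dies.”

The flask showed that the reagent has run out first, with reagent at 0% of its charge, 17.1% left-handed product and 37.1% right-handed substrate.

    free catalyst + right-handed substrate ⇌ catalyst intermediate B (K = 17.0 /M, k = 29000 /M/min)
    free catalyst + left-handed substrate ⇌ catalyst intermediate A (K = 2.00 /M, k = 69000 /M/min)
    reagent + free catalyst → spent catalyst (k = 1.00 /M/min)
    reagent + catalyst intermediate B → free catalyst + right-handed product (k = 150 /M/min)
    reagent + catalyst intermediate A → free catalyst + left-handed product (k = 1800 /M/min)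

The lead in this flask was 2.1 points against my 2 points. For the neighbour charged with 0.16 M of reagent, share 50.0%, the same s gave a lead of 2.8 points, and that flask held 27.9% left-handed product and 28.1% right-handed substrate. This flask's left-handed product rested mainly on the undoing of catalyst intermediate B into free catalyst and right-handed substrate. In the run without that undoing, left-handed product fell from 17.1% to 0.204%.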